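**Retrosynthetic overview**

1. Locants: chromanone O1, C2–C4, C4a, C5–C8, C8a (rings A and B); bridge CH2 = C9; pyranone ring C = O1', C2'–C6', with C6' bearing C9.
2. Feature: ring C is a 4-hydroxy-2-pyranone hanging through C9 on the labile ketal carbon C2, and its O1'–C6'–C5'–C4' part is a masked acylketene. Ring C is therefore closed last, in neutral medium, from a C2-bound dioxinonylmethyl group and 1,1-bis(benzyloxy)ethene (forms C3'–C4' and O1'–C2'), followed by hydrogenolysis.
3. C2 (the only stereocentre) and the C2–C9 bond come from an enantioselective vinylogous Mukaiyama addition of the dioxinone dienol silane to a 2-(arylmethoxy)-4-silyloxybenzopyrylium ion. The ketal oxygen carries 2-naphthylmethyl (cleaved faster than benzyl on palladium and removable on its own); the phenol carries benzyl.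
4. The 2-alkoxychromone is made from a 2-hydroxyacetophenone by CS2 annulation, S-methylation, oxidation and sulfinate displacement, because O-alkylation of a 4-hydroxycoumarin favours the 4-oxygen. The ring A pattern comes from Kumada coupling and Friedel–Crafts acetylation of 1-bromo-3,5-dimethoxybenzene.
5. Ring order: A (purchased), B (step 5), C (step 13).

Key step: step 13

Assumption: the C2 hemiketal of the target can racemise through ring–chain tautomerism to the open 1,3-diketone, so it is taken to be configurationally stable in neutral aprotic medium at or below 20 °C and step 14 is run and worked up that way; the sense of induction in step 10 cannot be predicted and is fixed by choosing the catalyst antipode in a pilot run.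

**Route**

Step 1
Reactants: 1 1-bromo-3,5-dimethoxybenzene; 2 1-bromo-3-methylbutane
Product: 4 1,3-dimethoxy-5-(3-methylbutyl)benzene, via 3-methylbutylmagnesium bromide 3 (not isolated)
Conditions: 2, Mg, THF, 40 °C; then 1, NiCl2(Ph2PCH2CH2CH2PPh2) (2 mol%), THF, 0 → 65 °C
Reagents that add atoms: none
Why: Kumada coupling, in which the primary alkyl Grignard reagent transmetalates to the aryl–nickel species and the chelating diphosphine favours reductive elimination over β-hydride loss.

Step 2
Reactants: 4 1,3-dimethoxy-5-(3-methylbutyl)benzene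
Product: 5 1-[2,4-dimethoxy-6-(3-methylbutyl)phenyl]ethan-1-one
Conditions: AcCl, AlCl3, CH2Cl2, −10 → 0 °C
Reagents that add atoms: acetyl chloride, CC(=O)Cl
Why: Friedel–Crafts acylation of a 5-alkylresorcinol dimethyl ether goes para to one methoxy group and ortho to the other, the position between the two methoxy groups being the less reactive one; any ortho-demethylated material converges in step 3.

Step 3
Reactants: 5 1-[2,4-dimethoxy-6-(3-methylbutyl)phenyl]ethan-1-one
Product: 6 1-[2,4-dihydroxy-6-(3-methylbutyl)phenyl]ethan-1-one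
Conditions: BBr3 (3.5 equiv), CH2Cl2, −78 → 20 °C; then H2O
Reagents that add atoms: none
Why: Lewis-acid cleavage of aryl methyl ethers, which removes both methyl groups and leaves the aryl ketone and the alkyl chain untouched.

Step 4
Reactants: 6 1-[2,4-dihydroxy-6-(3-methylbutyl)phenyl]ethan-1-one
Product: 7 1-[4-(benzyloxy)-2-hydroxy-6-(3-methylbutyl)phenyl]ethan-1-one
Conditions: BnBr (1.05 equiv), K2CO3, acetone, 56 °C
Reagents that add atoms: benzyl bromide, BrCc1ccccc1
Why: Williamson etherification is selective for the 4-hydroxyl because the 2-hydroxyl is held in a hydrogen bond to the ketone and is far less nucleophilic.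

Step 5
Reactants: 7 1-[4-(benzyloxy)-2-hydroxy-6-(3-methylbutyl)phenyl]ethan-1-one
Product: 8 7-(benzyloxy)-4-hydroxy-5-(3-methylbutyl)-2H-chromene-2-thione
Conditions: CS2, KOt-Bu (3.5 equiv), THF, 0 → 20 °C; then 1 M HCl
Reagents that add atoms: carbon disulfide, S=C=S
Why: Base-mediated annulation of a 2-hydroxyacetophenone with CS2, in which the ketone enolate adds to CS2 and the phenoxide closes ring B on the dithiocarboxylate by addition–elimination with loss of hydrosulfide.

Step 6
Reactants: 8 7-(benzyloxy)-4-hydroxy-5-(3-methylbutyl)-2H-chromene-2-thione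
Product: 9 7-(benzyloxy)-5-(3-methylbutyl)-2-(methylsulfanyl)-4H-chromen-4-one
Conditions: MeI (1.1 equiv), K2CO3, acetone, 20 °C
Reagents that add atoms: iodomethane, CI
Why: S-alkylation of the ambident anion at its soft sulfur terminus, which fixes the chromen-4-one form.

Step 7
Reactants: 9 7-(benzyloxy)-5-(3-methylbutyl)-2-(methylsulfanyl)-4H-chromen-4-one
Product: 10 7-(benzyloxy)-2-(methanesulfonyl)-5-(3-methylbutyl)-4H-chromen-4-one
Conditions: mCPBA (2.3 equiv), CH2Cl2, 0 → 20 °C
Reagents that add atoms: 3-chloroperoxybenzoic acid, OOC(=O)c1cccc(Cl)c1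
Why: Peracid oxidation of sulfide to sulfone; the electron-poor enone double bond and the benzyl ether do not react.

Step 8
Reactants: 10 7-(benzyloxy)-2-(methanesulfonyl)-5-(3-methylbutyl)-4H-chromen-4-one
Product: 11 7-(benzyloxy)-5-(3-methylbutyl)-2-(naphthalen-2-ylmethoxy)-4H-chromen-4-one
Conditions: naphthalen-2-ylmethanol (1.1 equiv), NaH (1.1 equiv), THF, 0 °C; then 10, −20 → 0 °C
Reagents that add atoms: naphthalen-2-ylmethanol, OCc1ccc2ccccc2c1
Why: Vinylic addition–elimination at C2, in which the alkoxide adds in a conjugate sense and methanesulfinate leaves, so the arylmethoxy group is placed on C2 without regiochemical ambiguity.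

Step 9
Reactants: 12 2,2,6-trimethyl-4H-1,3-dioxin-4-one
Product: 14 [(2,2-dimethyl-6-methylidene-6H-1,3-dioxin-4-yl)oxy]trimethylsilane, via lithium dienolate 13 (not isolated)
Conditions: LiN(i-Pr)2, THF, −78 °C; then Me3SiCl, −78 → 0 °C; non-aqueous work-up
Reagents that add atoms: chlorotrimethylsilane, C[Si](C)(C)Cl
Why: Kinetic γ-deprotonation of the dioxinone methyl group and O-silylation of the dienolate, the standard preparation of this vinylogous silyl ketene acetal.

Step 10
Reactants: 11 7-(benzyloxy)-5-(3-methylbutyl)-2-(naphthalen-2-ylmethoxy)-4H-chromen-4-one; 14 [(2,2-dimethyl-6-methylidene-6H-1,3-dioxin-4-yl)oxy]trimethylsilane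
Product: 17 (R)-7-(benzyloxy)-2-[(2,2-dimethyl-4-oxo-4H-1,3-dioxin-6-yl)methyl]-5-(3-methylbutyl)-2-(naphthalen-2-ylmethoxy)chroman-4-one, via benzopyrylium triflate 15 (not isolated), via silyl enol ether 16 (not isolated)
Conditions: t-BuMe2SiOTf (1.1 equiv), toluene, −40 °C; 4,5-dihydro-3H-dinaphtho[2,1-c:1',2'-e]silepine-4,4-diol (single antipode, 20 mol%), then 14 (1.5 equiv), −78 °C; then Bu4NF/AcOH (1:1), THF, −78 → −20 °C
Reagents that add atoms: none
Why: Proposed new method: silylation of the chromone carbonyl gives the 2-alkoxy-4-silyloxybenzopyrylium triflate 15, the chiral silanediol binds the triflate through two hydrogen bonds so that the planar cation sits in a chiral ion pair, and the dienol silane attacks the dialkoxycarbenium carbon C2 through its γ-CH2 on the unshielded face, which sets C2 as (R) with the proper catalyst antipode; buffered fluoride then frees the C4 ketone without acid (which would ionise the ketal) and without a long-lived enolate (which would expel the alkoxide); the closest known reaction type is the anion-binding-catalysed enantioselective Mukaiyama addition of silyl ketene acetals to 4-silyloxybenzopyrylium triflates from 2-unsubstituted chromones, here extended to a 2-alkoxy cation, a ketal stereocentre and a vinylogous nucleophile.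

Step 11
Reactants: 18 2-bromo-1,1-diethoxyethane
Product: 19 2-bromo-1,1-bis(benzyloxy)ethane
Conditions: BnOH (2.0 equiv), TsOH·H2O (1 mol%), 90 °C, EtOH distilled off under reduced pressure
Reagents that add atoms: benzyl alcohol, OCc1ccccc1
Why: Acid-catalysed transacetalisation driven by removal of the more volatile ethanol.

Step 12
Reactants: 19 2-bromo-1,1-bis(benzyloxy)ethane
Product: 20 1,1-bis(benzyloxy)ethene
Conditions: KOt-Bu (1.3 equiv), THF, 0 → 20 °C; filtration through basic Al2O3, short-path distillation in base-washed glass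
Reagents that add atoms: none
Why: Base-induced dehydrobromination (E2) of an α-bromo acetal, the classical route to ketene acetals; the product is kept free of alcohol and acid.

Step 13
Reactants: 17 (R)-7-(benzyloxy)-2-[(2,2-dimethyl-4-oxo-4H-1,3-dioxin-6-yl)methyl]-5-(3-methylbutyl)-2-(naphthalen-2-ylmethoxy)chroman-4-one; 20 1,1-bis(benzyloxy)ethene
Product: 23 (R)-7-(benzyloxy)-2-{[6-(benzyloxy)-4-oxo-4H-pyran-2-yl]methyl}-5-(3-methylbutyl)-2-(naphthalen-2-ylmethoxy)chroman-4-one, via acylketene 21 (not isolated), via dihydropyranone 22 (not isolated)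
Conditions: 20 (4 equiv), toluene, 110 °C, 17 added over 2 h, acetone swept out with N2
Reagents that add atoms: none
Why: A retro-[4+2] fragmentation of the dioxinone at 110 °C releases acetone and acylketene 21, whose 1-oxadiene (O1'=C6'–C5'=C4') combines with the electron-rich alkene of 20 in a hetero-Diels–Alder reaction, the closest known reaction type being the trapping of thermally generated acylketenes by ketene acetals and enol ethers to give 4-pyranones. Ring C closes in this intermolecular [4+2] event, which forms C3'–C4' and O1'–C2' (if it runs stepwise through a zwitterion, C3'–C4' forms first and the enolate oxygen closes the ring by 6-exo-trig attack on the dialkoxycarbenium carbon), and adduct 22 aromatises by loss of benzyl alcohol from the orthoester carbon C2'. No stereocentre is formed, and C2 is not touched because the medium is neutral and aprotic. The step needs regioselectivity, which the polarity match secures: the nucleophilic CH2 of the ketene acetal bonds to the electrophilic ketene carbon C4' and the acyl oxygen O1' to the dioxygenated carbon. It also needs chemoselectivity against capture of the acylketene by the benzyl alcohol set free, which the fourfold excess of 20 (it outcompetes the alcohol and can scavenge it as the orthoester) and the slow addition of 17 should secure.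

Step 14
Reactants: 23 (R)-7-(benzyloxy)-2-{[6-(benzyloxy)-4-oxo-4H-pyran-2-yl]methyl}-5-(3-methylbutyl)-2-(naphthalen-2-ylmethoxy)chroman-4-one
Product: 24 (R)-2,7-dihydroxy-2-[(4-hydroxy-2-oxo-2H-pyran-6-yl)methyl]-5-(3-methylbutyl)chroman-4-one
Conditions: H2 (1 atm), 10% Pd/C, EtOAc, 20 °C; filtration, evaporation below 25 °C
Reagents that add atoms: none
Why: Heterogeneous hydrogenolysis in neutral solvent cleaves the 2-naphthylmethyl ketal ether and both benzyl ethers at the arylmethyl carbon, so no bond to C2 is broken and its configuration is kept, and the 2-hydroxy-4-pyranone formed tautomerises to the 4-hydroxy-2-pyranone.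

**Compound list**

1 | 1-bromo-3,5-dimethoxybenzene | COc1cc(Br)cc(OC)c1 | starting material
2 | 1-bromo-3-methylbutane | CC(C)CCBr | starting material
3 | 3-methylbutylmagnesium bromide | CC(C)CC[Mg]Br | intermediate
4 | 1,3-dimethoxy-5-(3-methylbutyl)benzene | COc1cc(CCC(C)C)cc(OC)c1 | intermediate
5 | 1-[2,4-dimethoxy-6-(3-methylbutyl)phenyl]ethan-1-one | COc1cc(CCC(C)C)c(C(C)=O)c(OC)c1 | intermediate
6 | 1-[2,4-dihydroxy-6-(3-methylbutyl)phenyl]ethan-1-one | CC(C)CCc1cc(O)cc(O)c1C(C)=O | intermediate
7 | 1-[4-(benzyloxy)-2-hydroxy-6-(3-methylbutyl)phenyl]ethan-1-one | CC(C)CCc1cc(OCc2ccccc2)cc(O)c1C(C)=O | intermediate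
8 | 7-(benzyloxy)-4-hydroxy-5-(3-methylbutyl)-2H-chromene-2-thione | CC(C)CCc1cc(OCc2ccccc2)cc2oc(=S)cc(O)c12 | intermediate
9 | 7-(benzyloxy)-5-(3-methylbutyl)-2-(methylsulfanyl)-4H-chromen-4-one | CC(C)CCc1cc(OCc2ccccc2)cc2oc(SC)cc(=O)c12 | intermediate
10 | 7-(benzyloxy)-2-(methanesulfonyl)-5-(3-methylbutyl)-4H-chromen-4-one | CC(C)CCc1cc(OCc2ccccc2)cc2oc(S(C)(=O)=O)cc(=O)c12 | intermediate
11 | 7-(benzyloxy)-5-(3-methylbutyl)-2-(naphthalen-2-ylmethoxy)-4H-chromen-4-one | CC(C)CCc1cc(OCc2ccccc2)cc2oc(OCc3ccc4ccccc4c3)cc(=O)c12 | intermediate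
12 | 2,2,6-trimethyl-4H-1,3-dioxin-4-one | CC1=CC(=O)OC(C)(C)O1 | starting material
13 | lithium 2,2-dimethyl-6-methylidene-6H-1,3-dioxin-4-olate | C=C1C=C(O[Li])OC(C)(C)O1 | intermediate
14 | [(2,2-dimethyl-6-methylidene-6H-1,3-dioxin-4-yl)oxy]trimethylsilane | C=C1C=C(O[Si](C)(C)C)OC(C)(C)O1 | intermediate
15 | 7-(benzyloxy)-4-[(tert-butyldimethylsilyl)oxy]-5-(3-methylbutyl)-2-(naphthalen-2-ylmethoxy)-1-benzopyrylium trifluoromethanesulfonate | CC(C)CCc1cc(OCc2ccccc2)cc2[o+]c(OCc3ccc4ccccc4c3)cc(O[Si](C)(C)C(C)(C)C)c12.[O-]S(=O)(=O)C(F)(F)F | intermediate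
16 | (R)-6-{[7-(benzyloxy)-4-[(tert-butyldimethylsilyl)oxy]-5-(3-methylbutyl)-2-(naphthalen-2-ylmethoxy)-2H-chromen-2-yl]methyl}-2,2-dimethyl-4H-1,3-dioxin-4-one | CC(C)CCc1cc(OCc2ccccc2)cc2c1C(O[Si](C)(C)C(C)(C)C)=C[C@@](OCc1ccc3ccccc3c1)(CC1=CC(=O)OC(C)(C)O1)O2 | intermediate
17 | (R)-7-(benzyloxy)-2-[(2,2-dimethyl-4-oxo-4H-1,3-dioxin-6-yl)methyl]-5-(3-methylbutyl)-2-(naphthalen-2-ylmethoxy)chroman-4-one | CC(C)CCc1cc(OCc2ccccc2)cc2c1C(=O)C[C@@](OCc1ccc3ccccc3c1)(CC1=CC(=O)OC(C)(C)O1)O2 | intermediate
18 | 2-bromo-1,1-diethoxyethane | CCOC(CBr)OCC | starting material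
19 | 2-bromo-1,1-bis(benzyloxy)ethane | BrCC(OCc1ccccc1)OCc1ccccc1 | intermediate
20 | 1,1-bis(benzyloxy)ethene | C=C(OCc1ccccc1)OCc1ccccc1 | intermediate
21 | (R)-4-[7-(benzyloxy)-5-(3-methylbutyl)-2-(naphthalen-2-ylmethoxy)-4-oxochroman-2-yl]-3-oxobut-1-en-1-one | CC(C)CCc1cc(OCc2ccccc2)cc2c1C(=O)C[C@@](OCc1ccc3ccccc3c1)(CC(=O)C=C=O)O2 | intermediate
22 | (R)-7-(benzyloxy)-2-{[6,6-bis(benzyloxy)-4-oxo-5,6-dihydro-4H-pyran-2-yl]methyl}-5-(3-methylbutyl)-2-(naphthalen-2-ylmethoxy)chroman-4-one | CC(C)CCc1cc(OCc2ccccc2)cc2c1C(=O)C[C@@](OCc1ccc3ccccc3c1)(CC1=CC(=O)CC(OCc3ccccc3)(OCc3ccccc3)O1)O2 | intermediate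
23 | (R)-7-(benzyloxy)-2-{[6-(benzyloxy)-4-oxo-4H-pyran-2-yl]methyl}-5-(3-methylbutyl)-2-(naphthalen-2-ylmethoxy)chroman-4-one | CC(C)CCc1cc(OCc2ccccc2)cc2c1C(=O)C[C@@](OCc1ccc3ccccc3c1)(Cc1cc(=O)cc(OCc3ccccc3)o1)O2 | intermediate
24 | (R)-2,7-dihydroxy-2-[(4-hydroxy-2-oxo-2H-pyran-6-yl)methyl]-5-(3-methylbutyl)chroman-4-one | CC(C)CCc1cc(O)cc2c1C(=O)C[C@@](O)(Cc1cc(O)cc(=O)o1)O2 | target

**Step count and risks**

Total step count: 14. Longest linear sequence: 11 steps (steps 1 to 8, 10, 13, 14).

Steps most likely to fail: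

1. Step 10 (proposed new method). Facial discrimination at the planar 2-alkoxybenzopyrylium ion may be poor. The silyl triflate released can also re-ionise the new ketal by loss of the arylmethoxy group, which would erode enantiopurity or lead on to the achiral 2-substituted chromone. Arylmethyl transfer from the pyrylium oxygen is a further loss pathway. Fallback: set out from 11 and 14 and run the addition without the silanediol (t-BuMe2SiOTf, CH2Cl2, −78 °C, same buffered fluoride work-up), a plain silyl-triflate-mediated vinylogous Mukaiyama addition. This should give, through 15 and the racemic silyl enol ether F1, the racemic chromanone F2. The enantiomers of F2 are separated by preparative chromatography on a chiral stationary phase (amylose tris(3,5-dimethylphenylcarbamate), CO2/i-PrOH), the configuration is assigned by X-ray analysis, and the (R)-enantiomer re-enters the route as 17.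

2. Step 13. The benzyl alcohol liberated on aromatisation may intercept the acylketene as its β-keto ester. Prolonged heating may also cause β-elimination of naphthalen-2-ylmethanol from the β-alkoxy ketone to give the chromone, and the acylketene may dimerise. Fallback: set out from 12 and 20 and carry ring C into the addition step ready-made. Thermolysis of the simple dioxinone 12 with 20 in toluene at 110 °C should give, via acetylketene F3 and the 2,2-bis(benzyloxy)dihydropyranone F4, 2-(benzyloxy)-6-methyl-4H-pyran-4-one F5. This is the same cycloaddition, but on a substrate with no ketal to lose and with both partners usable in excess. LiN(SiMe3)2 at −78 °C should deprotonate the 6-methyl group to the lithium dienolate F6, which Me3SiCl converts to the silyl dienol ether F7. F7 is added through its exocyclic CH2 to benzopyrylium triflate 15 (from 11) under the conditions of step 10, and buffered fluoride cleavage of the resulting silyl enol ether F8 returns to the route at 23, bypassing 17.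

3. Step 14. The C5'–C6' double bond or the C4 ketone may be hydrogenated before the hindered ketal ether at C2 has been cleaved. Long contact with the catalyst may also open the hemiketal, with loss of configuration or dehydration to the chromone. Fallback: set out from 23 and unveil the hindered position first by oxidation. DDQ in CH2Cl2/pH 7 phosphate buffer at 0 °C should remove only the 2-naphthylmethyl group and give the free hemiketal F9 with both benzyl ethers intact. A brief hydrogenolysis (H2, 10% Pd/C, EtOAc) then has only two unhindered benzyl ethers to cleave and returns to the route at 24.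

**Further compounds**

F1 | step 10 | racemic 6-{[7-(benzyloxy)-4-[(tert-butyldimethylsilyl)oxy]-5-(3-methylbutyl)-2-(naphthalen-2-ylmethoxy)-2H-chromen-2-yl]methyl}-2,2-dimethyl-4H-1,3-dioxin-4-one | CC(C)CCc1cc(OCc2ccccc2)cc2c1C(O[Si](C)(C)C(C)(C)C)=CC(OCc1ccc3ccccc3c1)(CC1=CC(=O)OC(C)(C)O1)O2
F2 | step 10 | racemic 7-(benzyloxy)-2-[(2,2-dimethyl-4-oxo-4H-1,3-dioxin-6-yl)methyl]-5-(3-methylbutyl)-2-(naphthalen-2-ylmethoxy)chroman-4-one | CC(C)CCc1cc(OCc2ccccc2)cc2c1C(=O)CC(OCc1ccc3ccccc3c1)(CC1=CC(=O)OC(C)(C)O1)O2
F3 | step 13 | acetylketene (3-oxobut-1-en-1-one) | CC(=O)C=C=O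
F4 | step 13 | 2,2-bis(benzyloxy)-6-methyl-2,3-dihydro-4H-pyran-4-one | CC1=CC(=O)CC(OCc2ccccc2)(OCc2ccccc2)O1
F5 | step 13 | 2-(benzyloxy)-6-methyl-4H-pyran-4-one | Cc1cc(=O)cc(OCc2ccccc2)o1
F6 | step 13 | lithium 2-(benzyloxy)-6-methylidene-6H-pyran-4-olate | C=C1C=C(O[Li])C=C(OCc2ccccc2)O1
F7 | step 13 | {[2-(benzyloxy)-6-methylidene-6H-pyran-4-yl]oxy}trimethylsilane | C=C1C=C(O[Si](C)(C)C)C=C(OCc2ccccc2)O1
F8 | step 13 | (R)-2-(benzyloxy)-6-{[7-(benzyloxy)-4-[(tert-butyldimethylsilyl)oxy]-5-(3-methylbutyl)-2-(naphthalen-2-ylmethoxy)-2H-chromen-2-yl]methyl}-4H-pyran-4-one | CC(C)CCc1cc(OCc2ccccc2)cc2c1C(O[Si](C)(C)C(C)(C)C)=C[C@@](OCc1ccc3ccccc3c1)(Cc1cc(=O)cc(OCc3ccccc3)o1)O2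
F9 | step 14 | (R)-7-(benzyloxy)-2-{[6-(benzyloxy)-4-oxo-4H-pyran-2-yl]methyl}-2-hydroxy-5-(3-methylbutyl)chroman-4-one | CC(C)CCc1cc(OCc2ccccc2)cc2c1C(=O)C[C@@](O)(Cc1cc(=O)cc(OCc3ccccc3)o1)O2
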